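**Plan**

1. Numbering: ring B is C1 (bears the guaiacyl ring C1'–C6'), C2 (bears C9), C3 (bears C10), C4. Ring A is C4a–C8a with OMe at C6 and OH at C7 and C8.
2. Enabling feature: C1 is para-benzylic to the free C4' hydroxyl of the guaiacyl ring, so a C1 carbinol can lose water to a para-quinone methide. The neighbouring C2, as the enamine of a C9 aldehyde, can then attack C1 and close ring B.
3. Bonds cut: C1–C2 (ring B, key step), C1–C1' (aryl Grignard on a ring A aldehyde), C1–C8a (formylation of ring A), C3–C4 (alkylation of a pent-4-enoyl imide with 3,4,5-trimethoxybenzyl bromide).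
4. Forward order: chain and ring A are joined at C3–C4. The formyl carbon C1 then enters ring A and directs removal of the C8 and C7 methyl ethers. Guaiacyl addition, alkene cleavage to the C9 aldehyde, closure of ring B, reduction and debenzylation follow.
5. Stereochemistry: C3 comes from the (R)-4-benzyloxazolidinone auxiliary. C2 and C1 are set by C3 during ring closure (all-trans). The carbinol configuration at C1 is erased in the planar quinone methide.

Key step: step 12

Remark: the carbinol epimers of 18–21 are assumed to need no separation, because C1 becomes planar in 22. The CIP label of C3 changes from S (7–18) to R (19 onwards) only through a change in substituent priorities.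

**Step 1**
Reactants: 1 (4R)-4-benzyl-1,3-oxazolidin-2-one; 2 pent-4-enoyl chloride
Product: 4 (4R)-4-benzyl-3-(pent-4-enoyl)-1,3-oxazolidin-2-one, via lithium oxazolidinide 3 (not isolated)
Conditions: n-BuLi, THF, −78 °C; then 2, −78 → 0 °C
Reagents that add atoms: none
Why: N-acylation of the lithiated Evans auxiliary by the acid chloride; no stereocentre is formed.

**Step 2**
Reactants: 4 (4R)-4-benzyl-3-(pent-4-enoyl)-1,3-oxazolidin-2-one; 5 5-(bromomethyl)-1,2,3-trimethoxybenzene (3,4,5-trimethoxybenzyl bromide)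
Product: 7 (4R)-4-benzyl-3-[(2S)-2-(3,4,5-trimethoxybenzyl)pent-4-enoyl]-1,3-oxazolidin-2-one, via sodium Z-enolate 6 (not isolated)
Conditions: NaN(SiMe3)2, THF, −78 °C; then 5, −78 → −40 °C
Reagents that add atoms: none
Why: Evans asymmetric alkylation; the chelated Z-enolate should be attacked by the benzylic bromide on the face away from the C4 benzyl group of the (R)-auxiliary, which sets C3 (2S in the acyl chain, the arrangement that is 3R in the target).

**Step 3**
Reactants: 7 (4R)-4-benzyl-3-[(2S)-2-(3,4,5-trimethoxybenzyl)pent-4-enoyl]-1,3-oxazolidin-2-one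
Product: 8 (2S)-2-(3,4,5-trimethoxybenzyl)pent-4-en-1-ol
Conditions: LiBH4, MeOH (1.1 equiv), Et2O, 0 °C
Reagents that add atoms: none
Why: Reductive cleavage of the N-acyl oxazolidinone at the exocyclic carbonyl gives the C10 alcohol and returns the auxiliary without touching C3.

**Step 4**
Reactants: 8 (2S)-2-(3,4,5-trimethoxybenzyl)pent-4-en-1-ol
Product: 9 (2S)-2-(3,4,5-trimethoxybenzyl)pent-4-en-1-yl pivalate
Conditions: t-BuCOCl, pyridine, DMAP (cat.), CH2Cl2, 0 °C → rt
Reagents that add atoms: pivaloyl chloride, CC(C)(C)C(=O)Cl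
Why: Acylation of the primary alcohol; the pivalate is chosen because it should withstand POCl3, BCl3, a Grignard reagent at low temperature, periodate and fluoride, and falls off in the final hydride reduction.

**Step 5**
Reactants: 9 (2S)-2-(3,4,5-trimethoxybenzyl)pent-4-en-1-yl pivalate
Product: 11 (2S)-2-(2-formyl-3,4,5-trimethoxybenzyl)pent-4-en-1-yl pivalate, via aryl iminium salt 10 (not isolated)
Conditions: POCl3, DMF, 0 → 70 °C; then aq. NaOAc, rt
Reagents that add atoms: N,N-dimethylformamide, CN(C)C=O (formyl carbon); water, O (formyl oxygen on hydrolysis)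
Why: Vilsmeier–Haack formylation; the two free ring positions are equivalent, so a single aldehyde is expected, with the new carbon (C1) next to the future C8 oxygen, as in the formylation of 3,4,5-trimethoxytoluene.

**Step 6**
Reactants: 11 (2S)-2-(2-formyl-3,4,5-trimethoxybenzyl)pent-4-en-1-yl pivalate
Product: 13 (2S)-2-(2-formyl-3,4-dihydroxy-5-methoxybenzyl)pent-4-en-1-yl pivalate, via cyclic chloroborate 12 (not isolated)
Conditions: BCl3 (1 M in CH2Cl2, 3 equiv), CH2Cl2, −78 °C → rt; then H2O, 0 °C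
Reagents that add atoms: none
Why: Chelation-controlled Lewis acid ether cleavage; BCl3 held by the formyl oxygen should remove the ortho methyl ether (C8 oxygen) and then its neighbour (C7 oxygen) through the cyclic borate, while the methoxy para to the aldehyde (C6) lies outside the chelate, as in the known 2,3-bis-demethylation of 2,3,4-trimethoxybenzaldehyde.

**Step 7**
Reactants: 13 (2S)-2-(2-formyl-3,4-dihydroxy-5-methoxybenzyl)pent-4-en-1-yl pivalate
Product: 14 (2S)-2-[3,4-bis(benzyloxy)-2-formyl-5-methoxybenzyl]pent-4-en-1-yl pivalate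
Conditions: BnBr, K2CO3, DMF, 60 °C
Reagents that add atoms: benzyl bromide, BrCc1ccccc1
Why: Williamson etherification of both phenols masks the ring A oxygens, so that ring A cannot later form a quinone methide of its own.

**Step 8**
Reactants: 15 4-bromo-2-methoxyphenol
Product: 16 (4-bromo-2-methoxyphenoxy)(tert-butyl)dimethylsilane
Conditions: t-BuMe2SiCl, imidazole, CH2Cl2, rt
Reagents that add atoms: tert-butyl(chloro)dimethylsilane, CC(C)(C)[Si](C)(C)Cl
Why: Silylation of the phenol allows Grignard formation and protects the guaiacol from periodate in step 10.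

**Step 9**
Reactants: 16 (4-bromo-2-methoxyphenoxy)(tert-butyl)dimethylsilane; 14 (2S)-2-[3,4-bis(benzyloxy)-2-formyl-5-methoxybenzyl]pent-4-en-1-yl pivalate
Product: 18 (2S)-2-{3,4-bis(benzyloxy)-2-[(4-{[tert-butyl(dimethyl)silyl]oxy}-3-methoxyphenyl)(hydroxy)methyl]-5-methoxybenzyl}pent-4-en-1-yl pivalate (both carbinol epimers), via aryl Grignard reagent 17 (not isolated)
Conditions: 16, Mg turnings, THF, 50 °C; then 14, THF, −40 → 0 °C; aq. NH4Cl
Reagents that add atoms: none
Why: Grignard addition to the aldehyde forms C1–C1'; at low temperature the hindered pivalate should be spared, and the new carbinol centre forms as an epimer mixture that is erased in step 12.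

**Step 10**
Reactants: 18 (2S)-2-{3,4-bis(benzyloxy)-2-[(4-{[tert-butyl(dimethyl)silyl]oxy}-3-methoxyphenyl)(hydroxy)methyl]-5-methoxybenzyl}pent-4-en-1-yl pivalate
Product: 20 (2R)-2-{3,4-bis(benzyloxy)-2-[(4-{[tert-butyl(dimethyl)silyl]oxy}-3-methoxyphenyl)(hydroxy)methyl]-5-methoxybenzyl}-4-oxobutyl pivalate, via vicinal diol 19 (not isolated)
Conditions: OsO4 (2 mol %), NaIO4 (4 equiv), 2,6-lutidine, 1,4-dioxane–H2O (3:1), rt
Reagents that add atoms: osmium tetroxide, O=[Os](=O)(=O)=O (delivers the aldehyde oxygen; turned over by sodium periodate, [Na+].[O-]I(=O)(=O)=O)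
Why: Lemieux–Johnson oxidation; catalytic dihydroxylation of the terminal alkene and periodate cleavage of the diol give the C9 aldehyde, the phenol staying silylated because periodate oxidises free guaiacols.

**Step 11**
Reactants: 20 (2R)-2-{3,4-bis(benzyloxy)-2-[(4-{[tert-butyl(dimethyl)silyl]oxy}-3-methoxyphenyl)(hydroxy)methyl]-5-methoxybenzyl}-4-oxobutyl pivalate
Product: 21 (2R)-2-{3,4-bis(benzyloxy)-2-[hydroxy(4-hydroxy-3-methoxyphenyl)methyl]-5-methoxybenzyl}-4-oxobutyl pivalate
Conditions: Bu4NF, AcOH, THF, 0 °C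
Reagents that add atoms: none
Why: Fluoride desilylation of the aryl silyl ether, buffered with acetic acid so that aldol chemistry of the aldehyde and premature ionisation of the carbinol are avoided; the product would be used without delay.

**Step 12**
Reactants: 21 (2R)-2-{3,4-bis(benzyloxy)-2-[hydroxy(4-hydroxy-3-methoxyphenyl)methyl]-5-methoxybenzyl}-4-oxobutyl pivalate
Product: 24 (1S,2R,3R)-7,8-bis(benzyloxy)-1-(4-hydroxy-3-methoxyphenyl)-6-methoxy-3-(pivaloyloxymethyl)-1,2,3,4-tetrahydronaphthalene-2-carbaldehyde, via quinone methide aldehyde 22 (not isolated), via quinone methide enamine 23 (not isolated)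
Conditions: pyrrolidine (30 mol %), (PhO)2P(O)OH (30 mol %), CHCl3, 40 °C
Reagents that add atoms: none
Why: The acid should promote loss of water from the para-hydroxybenzhydrol to give quinone methide 22, planar at C1, while pyrrolidine condenses with the C9 aldehyde to the E-enamine 23, whose C2 adds to C1 as the phenol is regenerated; hydrolysis of the iminium returns the amine. The closest known reaction type is the amine-catalysed alpha-alkylation of aldehydes by 1,6-addition to para-quinone methides, including those formed in situ from para-hydroxybenzyl alcohols under acid, together with the related SN1-type enamine alkylation by benzhydrols. Ring B closes in the 6-exo-trig mode at the exocyclic methide carbon (enolexo with respect to the enamine). C2 is controlled by the C3 stereocentre, because the half-chair with the C3 pivaloyloxymethyl group equatorial lets C2 bond on the face that places C9 equatorial and trans to C10, and C2 remains correctable through enamine–iminium exchange; C1 is set relative to C2 by the anti approach of the quinoid ring and the enamine C9–N unit across the forming bond, which puts the aryl group trans to C9. The step needs C1 as the only electrophilic carbon and C2 as the only nucleophilic one: the C7 and C8 oxygens are benzylated so ring A cannot form a quinone methide, the free C4' hydroxyl is para to C1, and only C2 can reach C1 through a six-membered transition state.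

**Step 13**
Reactants: 24 (1S,2R,3R)-7,8-bis(benzyloxy)-1-(4-hydroxy-3-methoxyphenyl)-6-methoxy-3-(pivaloyloxymethyl)-1,2,3,4-tetrahydronaphthalene-2-carbaldehyde
Product: 25 (1S,2R,3R)-[7,8-bis(benzyloxy)-1-(4-hydroxy-3-methoxyphenyl)-6-methoxy-1,2,3,4-tetrahydronaphthalene-2,3-diyl]dimethanol
Conditions: LiAlH4, THF, 0 °C → rt; then H2O, aq. NaOH
Reagents that add atoms: none
Why: Hydride reduction; LiAlH4 should reduce the C9 aldehyde and cleave the C10 pivalate in one operation, hydride addition being much faster than enolisation so that C2 keeps its configuration.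

**Step 14**
Reactants: 25 (1S,2R,3R)-[7,8-bis(benzyloxy)-1-(4-hydroxy-3-methoxyphenyl)-6-methoxy-1,2,3,4-tetrahydronaphthalene-2,3-diyl]dimethanol
Product: 26 (1S,2R,3R)-1-(4-hydroxy-3-methoxyphenyl)-2,3-bis(hydroxymethyl)-6-methoxy-1,2,3,4-tetrahydronaphthalene-7,8-diol (CNP0219328.1)
Conditions: H2 (1 atm), Pd/C (10 wt % palladium on carbon), EtOAc–MeOH, rt
Reagents that add atoms: none
Why: Catalytic hydrogenolysis of the two aryl benzyl ethers; C1 carries no benzylic heteroatom bond, so the three stereocentres should be untouched.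

**Compound list**

1 | (4R)-4-benzyl-1,3-oxazolidin-2-one | O=C1N[C@H](Cc2ccccc2)CO1 | starting material
2 | pent-4-enoyl chloride | C=CCCC(=O)Cl | starting material
3 | lithium salt of 1 (lithium oxazolidinide) | [Li+].O=C1[N-][C@H](Cc2ccccc2)CO1 | intermediate (not isolated)
4 | (4R)-4-benzyl-3-(pent-4-enoyl)-1,3-oxazolidin-2-one | C=CCCC(=O)N1[C@H](Cc2ccccc2)COC1=O | intermediate
5 | 5-(bromomethyl)-1,2,3-trimethoxybenzene | COc1cc(CBr)cc(OC)c1OC | starting material
6 | sodium Z-enolate of 4 | [Na+].C=CC/C=C(\[O-])N1[C@H](Cc2ccccc2)COC1=O | intermediate (not isolated)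
7 | (4R)-4-benzyl-3-[(2S)-2-(3,4,5-trimethoxybenzyl)pent-4-enoyl]-1,3-oxazolidin-2-one | C=CC[C@@H](Cc1cc(OC)c(OC)c(OC)c1)C(=O)N1[C@H](Cc2ccccc2)COC1=O | intermediate
8 | (2S)-2-(3,4,5-trimethoxybenzyl)pent-4-en-1-ol | C=CC[C@@H](Cc1cc(OC)c(OC)c(OC)c1)CO | intermediate
9 | (2S)-2-(3,4,5-trimethoxybenzyl)pent-4-en-1-yl pivalate | C=CC[C@@H](Cc1cc(OC)c(OC)c(OC)c1)COC(=O)C(C)(C)C | intermediate
10 | aryl iminium salt: dimethyl{[2,3,4-trimethoxy-6-((2S)-2-(pivaloyloxymethyl)pent-4-enyl)phenyl]methylidene}ammonium dichlorophosphate | C=CC[C@@H](Cc1cc(OC)c(OC)c(OC)c1C=[N+](C)C)COC(=O)C(C)(C)C.[O-]P(=O)(Cl)Cl | intermediate (not isolated)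
11 | (2S)-2-(2-formyl-3,4,5-trimethoxybenzyl)pent-4-en-1-yl pivalate | C=CC[C@@H](Cc1cc(OC)c(OC)c(OC)c1C=O)COC(=O)C(C)(C)C | intermediate
12 | cyclic chloroborate: (2S)-2-[(2-chloro-4-formyl-7-methoxy-1,3,2-benzodioxaborol-5-yl)methyl]pent-4-en-1-yl pivalate | C=CC[C@@H](Cc1cc(OC)c2OB(Cl)Oc2c1C=O)COC(=O)C(C)(C)C | intermediate (not isolated)
13 | (2S)-2-(2-formyl-3,4-dihydroxy-5-methoxybenzyl)pent-4-en-1-yl pivalate | C=CC[C@@H](Cc1cc(OC)c(O)c(O)c1C=O)COC(=O)C(C)(C)C | intermediate
14 | (2S)-2-[3,4-bis(benzyloxy)-2-formyl-5-methoxybenzyl]pent-4-en-1-yl pivalate | C=CC[C@@H](Cc1cc(OC)c(OCc2ccccc2)c(OCc3ccccc3)c1C=O)COC(=O)C(C)(C)C | intermediate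
15 | 4-bromo-2-methoxyphenol | COc1cc(Br)ccc1O | starting material
16 | (4-bromo-2-methoxyphenoxy)(tert-butyl)dimethylsilane | COc1cc(Br)ccc1O[Si](C)(C)C(C)(C)C | intermediate
17 | {4-[(tert-butyldimethylsilyl)oxy]-3-methoxyphenyl}magnesium bromide | COc1cc([Mg]Br)ccc1O[Si](C)(C)C(C)(C)C | intermediate (not isolated)
18 | (2S)-2-{3,4-bis(benzyloxy)-2-[(4-{[tert-butyl(dimethyl)silyl]oxy}-3-methoxyphenyl)(hydroxy)methyl]-5-methoxybenzyl}pent-4-en-1-yl pivalate, carbinol carbon as both epimers | C=CC[C@@H](Cc1cc(OC)c(OCc2ccccc2)c(OCc3ccccc3)c1C(O)c4ccc(O[Si](C)(C)C(C)(C)C)c(OC)c4)COC(=O)C(C)(C)C | intermediate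
19 | (2R)-2-{3,4-bis(benzyloxy)-2-[(4-{[tert-butyl(dimethyl)silyl]oxy}-3-methoxyphenyl)(hydroxy)methyl]-5-methoxybenzyl}-4,5-dihydroxypentyl pivalate, diastereomer mixture at the two carbinol carbons | OCC(O)C[C@@H](Cc1cc(OC)c(OCc2ccccc2)c(OCc3ccccc3)c1C(O)c4ccc(O[Si](C)(C)C(C)(C)C)c(OC)c4)COC(=O)C(C)(C)C | intermediate (not isolated)
20 | (2R)-2-{3,4-bis(benzyloxy)-2-[(4-{[tert-butyl(dimethyl)silyl]oxy}-3-methoxyphenyl)(hydroxy)methyl]-5-methoxybenzyl}-4-oxobutyl pivalate, both carbinol epimers | O=CC[C@@H](Cc1cc(OC)c(OCc2ccccc2)c(OCc3ccccc3)c1C(O)c4ccc(O[Si](C)(C)C(C)(C)C)c(OC)c4)COC(=O)C(C)(C)C | intermediate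
21 | (2R)-2-{3,4-bis(benzyloxy)-2-[hydroxy(4-hydroxy-3-methoxyphenyl)methyl]-5-methoxybenzyl}-4-oxobutyl pivalate, both carbinol epimers | O=CC[C@@H](Cc1cc(OC)c(OCc2ccccc2)c(OCc3ccccc3)c1C(O)c4ccc(O)c(OC)c4)COC(=O)C(C)(C)C | intermediate
22 | (2R)-2-{3,4-bis(benzyloxy)-5-methoxy-2-[(3-methoxy-4-oxocyclohexa-2,5-dien-1-ylidene)methyl]benzyl}-4-oxobutyl pivalate | O=CC[C@@H](Cc1cc(OC)c(OCc2ccccc2)c(OCc3ccccc3)c1C=C4C=CC(=O)C(OC)=C4)COC(=O)C(C)(C)C | intermediate (not isolated)
23 | (2R,3E)-2-{3,4-bis(benzyloxy)-5-methoxy-2-[(3-methoxy-4-oxocyclohexa-2,5-dien-1-ylidene)methyl]benzyl}-4-(pyrrolidin-1-yl)but-3-en-1-yl pivalate | C5CCCN5/C=C/[C@@H](Cc1cc(OC)c(OCc2ccccc2)c(OCc3ccccc3)c1C=C4C=CC(=O)C(OC)=C4)COC(=O)C(C)(C)C | intermediate (not isolated)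
24 | (1S,2R,3R)-7,8-bis(benzyloxy)-1-(4-hydroxy-3-methoxyphenyl)-6-methoxy-3-(pivaloyloxymethyl)-1,2,3,4-tetrahydronaphthalene-2-carbaldehyde | COc1cc([C@H]2c3c(cc(OC)c(OCc4ccccc4)c3OCc5ccccc5)C[C@@H](COC(=O)C(C)(C)C)[C@@H]2C=O)ccc1O | intermediate
25 | (1S,2R,3R)-[7,8-bis(benzyloxy)-1-(4-hydroxy-3-methoxyphenyl)-6-methoxy-1,2,3,4-tetrahydronaphthalene-2,3-diyl]dimethanol | COc1cc([C@H]2c3c(cc(OC)c(OCc4ccccc4)c3OCc5ccccc5)C[C@@H](CO)[C@@H]2CO)ccc1O | intermediate
26 | (1S,2R,3R)-1-(4-hydroxy-3-methoxyphenyl)-2,3-bis(hydroxymethyl)-6-methoxy-1,2,3,4-tetrahydronaphthalene-7,8-diol | COc1cc([C@H]2c3c(cc(OC)c(O)c3O)C[C@@H](CO)[C@@H]2CO)ccc1O | target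

**Step count and risks**

Total step count: 14. Longest linear sequence: 13 steps (steps 1–7 and 9–14); step 8 is the one-step side branch.

Steps most likely to fail:

Step 12. Ring closure may lose out to intermolecular capture of the quinone methide (by the amine, by water or by a second molecule), or the ring may close with a cis relationship between C1 and C2. The same C1–C2 bond would then be made by a Lewis-acid SN1 alkylation of a silyl enol ether (Mukaiyama type). Setting out from aldehyde 20, t-BuMe2SiOTf and Et3N in CH2Cl2 should convert the aldehyde into its silyl enol ether and silylate the carbinol, giving the tris-silyl enol ether F1. BF3·OEt2 in CH2Cl2 at −78 °C should ionise the benzhydryl silyl ether to a doubly stabilised diarylmethyl cation, which the enol ether carbon C2 captures to give the tetralin aldehyde aryl silyl ether F2. Bu4NF/AcOH in THF would then free the phenol and rejoin the route at 24; a C2 epimer could be corrected by brief exposure to DBU.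

Step 6. The second demethylation may be slow, and prolonged exposure to BCl3 could then erode the pivalate. The ring A operations would in that case be carried out at the imide stage, where no ester is present. Setting out from imide 7, Vilsmeier–Haack formylation should give the imide aldehyde F3, BCl3 the catechol aldehyde F4, and BnBr/K2CO3 the bis(benzyl) ether F5. LiBH4 would reduce imide and aldehyde together to the diol F6, MnO2 in CH2Cl2 would reoxidise only the benzylic alcohol to the hydroxy aldehyde F7, and pivaloylation of the remaining primary alcohol comes back to the route at 14.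

Step 5. Formylation at the position flanked by the benzylic CH2 and a methoxy group may stall, or the acidic medium at 70 °C may attack the alkene. The formyl group would then be introduced by halogen–metal exchange. Setting out from 9, NBS in MeCN at 0 °C should brominate the same (only) kind of free ring position to give the aryl bromide F8; n-BuLi in THF at −78 °C followed by DMF would deliver aldehyde 11, where the route is rejoined.

**Further compounds**

F1 | step 12 | (2R)-2-{3,4-bis(benzyloxy)-2-[{[tert-butyl(dimethyl)silyl]oxy}(4-{[tert-butyl(dimethyl)silyl]oxy}-3-methoxyphenyl)methyl]-5-methoxybenzyl}-4-{[tert-butyl(dimethyl)silyl]oxy}but-3-en-1-yl pivalate (enol ether E/Z and carbinol epimer mixture) | CC(C)(C)[Si](C)(C)OC=C[C@@H](Cc1cc(OC)c(OCc2ccccc2)c(OCc3ccccc3)c1C(O[Si](C)(C)C(C)(C)C)c4ccc(O[Si](C)(C)C(C)(C)C)c(OC)c4)COC(=O)C(C)(C)C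
F2 | step 12 | (1S,2R,3R)-7,8-bis(benzyloxy)-1-(4-{[tert-butyl(dimethyl)silyl]oxy}-3-methoxyphenyl)-6-methoxy-3-(pivaloyloxymethyl)-1,2,3,4-tetrahydronaphthalene-2-carbaldehyde | COc1cc([C@H]2c3c(cc(OC)c(OCc4ccccc4)c3OCc5ccccc5)C[C@@H](COC(=O)C(C)(C)C)[C@@H]2C=O)ccc1O[Si](C)(C)C(C)(C)C
F3 | step 6 | (4R)-4-benzyl-3-[(2S)-2-(2-formyl-3,4,5-trimethoxybenzyl)pent-4-enoyl]-1,3-oxazolidin-2-one | C=CC[C@@H](Cc1cc(OC)c(OC)c(OC)c1C=O)C(=O)N1[C@H](Cc2ccccc2)COC1=O
F4 | step 6 | (4R)-4-benzyl-3-[(2S)-2-(2-formyl-3,4-dihydroxy-5-methoxybenzyl)pent-4-enoyl]-1,3-oxazolidin-2-one | C=CC[C@@H](Cc1cc(OC)c(O)c(O)c1C=O)C(=O)N1[C@H](Cc2ccccc2)COC1=O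
F5 | step 6 | (4R)-4-benzyl-3-{(2S)-2-[3,4-bis(benzyloxy)-2-formyl-5-methoxybenzyl]pent-4-enoyl}-1,3-oxazolidin-2-one | C=CC[C@@H](Cc1cc(OC)c(OCc2ccccc2)c(OCc3ccccc3)c1C=O)C(=O)N1[C@H](Cc4ccccc4)COC1=O
F6 | step 6 | (2S)-2-[3,4-bis(benzyloxy)-2-(hydroxymethyl)-5-methoxybenzyl]pent-4-en-1-ol | C=CC[C@@H](Cc1cc(OC)c(OCc2ccccc2)c(OCc3ccccc3)c1CO)CO
F7 | step 6 | 2,3-bis(benzyloxy)-6-[(2S)-2-(hydroxymethyl)pent-4-en-1-yl]-4-methoxybenzaldehyde | C=CC[C@@H](Cc1cc(OC)c(OCc2ccccc2)c(OCc3ccccc3)c1C=O)CO
F8 | step 5 | (2S)-2-(2-bromo-3,4,5-trimethoxybenzyl)pent-4-en-1-yl pivalate | C=CC[C@@H](Cc1cc(OC)c(OC)c(OC)c1Br)COC(=O)C(C)(C)C
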